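**Retrosynthetic overview**
1. Target 26 ⇐ global hydrogenolysis of the benzyl-protected tridepside 25. 25 ⇐ two aryl-ester (depside) bonds: ring-A acid 12 + ring-B phenol 17 (allyl ester), then didepside acid 23 + ring-C phenol 20 (benzyl orsellinate).
2. Rings A, B and C ⇐ one building block, methyl orsellinate 6 (A: C5 bromination → boronate → OH; B: 4-O-Bn / 2-O-Me; C: ester exchange to benzyl).
3. 6 ⇐ methyl dihydroorsellinate 4 (bromine aromatisation, then debromination) ⇐ intermolecular Michael addition of methyl acetoacetate 1 to methyl crotonate 2 (the key C–C bond), followed by Dieckmann closure.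
4. Ring order: the only ring constructed is the orsellinate carbocycle (step 1, aromatised in steps 2–3). Three copies are then differentiated and joined A–B first, then AB–C.

Assumption: the target has no stereocentre, so nothing has to be set; the transient stereocentres of 3 and 4 (formed as racemic mixtures) disappear on aromatisation in step 2.

**Route**

Step 1
Reactants: 1 methyl acetoacetate; 2 methyl (E)-but-2-enoate (methyl crotonate)
Product: 4 methyl 6-methyl-2,4-dioxocyclohexane-1-carboxylate, via dimethyl 2-acetyl-3-methylpentanedioate 3 (not isolated)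
Conditions: NaOMe (1.1 eq), MeOH, reflux, 16 h; then aq HCl, 0 °C
Reagents that add atoms: none
Why: Michael addition of the acetoacetate enolate to the crotonate β-carbon joins the two fragments, and the adduct closes by Dieckmann (intramolecular Claisen) condensation driven by formation of the stable β-diketone enolate; the stereocentres arise uncontrolled and are erased in step 2.

Step 2
Reactants: 4 methyl 6-methyl-2,4-dioxocyclohexane-1-carboxylate
Product: 5 methyl 3,5-dibromo-2,4-dihydroxy-6-methylbenzoate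
Conditions: Br2 (3.1 eq), AcOH, 15 °C → rt, 16 h
Reagents that add atoms: bromine, BrBr
Why: Bromination–dehydrobromination of the enolised cyclohexane-1,3-dione aromatises the ring, and the resorcinol formed is brominated at both free positions, giving one crystalline product.

Step 3
Reactants: 5 methyl 3,5-dibromo-2,4-dihydroxy-6-methylbenzoate
Product: 6 methyl 2,4-dihydroxy-6-methylbenzoate (methyl orsellinate)
Conditions: H2 (1 atm), 10% Pd/C, NaOAc (2.5 eq), MeOH, rt
Reagents that add atoms: none
Why: Catalytic hydrodehalogenation cleaves both aryl C–Br bonds while ester and phenols are inert, with acetate taking up the HBr.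

Step 4
Reactants: 6 methyl 2,4-dihydroxy-6-methylbenzoate
Product: 7 methyl 2,4-bis(benzyloxy)-6-methylbenzoate
Conditions: BnBr (2.5 eq), K2CO3 (3 eq), DMF, 60 °C
Reagents that add atoms: benzyl bromide, BrCc1ccccc1
Why: Williamson ether synthesis, with DMF and heat ensuring that the hydrogen-bonded 2-OH is alkylated as well as the 4-OH.

Step 5
Reactants: 7 methyl 2,4-bis(benzyloxy)-6-methylbenzoate
Product: 8 methyl 4,6-bis(benzyloxy)-3-bromo-2-methylbenzoate (bromine at orsellinate C5)
Conditions: NBS (1.05 eq), MeCN, 0 °C → rt, dark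
Reagents that add atoms: N-bromosuccinimide, O=C1CCC(=O)N1Br
Why: Electrophilic aromatic substitution goes to C5 (para to one OBn, ortho to the other) and not to C3 between the two benzyloxy groups, as in the 2-bromination of 3,5-dimethoxytoluene; polar, dark conditions suppress benzylic radical bromination.

Step 6
Reactants: 8 methyl 4,6-bis(benzyloxy)-3-bromo-2-methylbenzoate
Product: 9 methyl 4,6-bis(benzyloxy)-2-methyl-3-(4,4,5,5-tetramethyl-1,3,2-dioxaborolan-2-yl)benzoate
Conditions: B2pin2 (1.5 eq), Pd(OAc)2 (3 mol %), SPhos (6 mol %), KOAc (3 eq), 1,4-dioxane, 90 °C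
Reagents that add atoms: bis(pinacolato)diboron, CC1(C)OB(OC1(C)C)B1OC(C)(C)C(C)(C)O1
Why: Miyaura borylation, in which the bulky electron-rich SPhos ligand allows oxidative addition into the di-ortho-substituted bromide and the weak base KOAc spares the ester and prevents Suzuki homocoupling.

Step 7
Reactants: 9 methyl 4,6-bis(benzyloxy)-2-methyl-3-(4,4,5,5-tetramethyl-1,3,2-dioxaborolan-2-yl)benzoate
Product: 10 methyl 4,6-bis(benzyloxy)-3-hydroxy-2-methylbenzoate
Conditions: 30% H2O2 (3 eq), 1 M aq NaOH (1.5 eq), THF, 0 °C → rt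
Reagents that add atoms: hydrogen peroxide, OO
Why: Boronate oxidation, in which hydroperoxide adds to boron and the aryl group migrates to oxygen, so the phenol appears exactly where the boron was; the hindered ester survives cold dilute base.

Step 8
Reactants: 10 methyl 4,6-bis(benzyloxy)-3-hydroxy-2-methylbenzoate
Product: 11 methyl 3,4,6-tris(benzyloxy)-2-methylbenzoate
Conditions: BnBr (1.3 eq), K2CO3 (2 eq), DMF, 60 °C
Reagents that add atoms: benzyl bromide, BrCc1ccccc1
Why: Williamson ether synthesis on the single free phenol.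

Step 9
Reactants: 11 methyl 3,4,6-tris(benzyloxy)-2-methylbenzoate
Product: 12 3,4,6-tris(benzyloxy)-2-methylbenzoic acid (tribenzyl 5-hydroxyorsellinic acid, ring A)
Conditions: KOH (10 eq), DMSO–H2O 4:1, 90 °C; then 2 M HCl
Reagents that add atoms: potassium hydroxide, [K+].[OH-]
Why: Saponification of the doubly ortho-substituted methyl ester by poorly solvated hydroxide in hot aqueous DMSO, conditions to which benzyl ethers are stable.

Step 10
Reactants: 6 methyl 2,4-dihydroxy-6-methylbenzoate
Product: 13 methyl 4-(benzyloxy)-2-hydroxy-6-methylbenzoate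
Conditions: BnBr (1.05 eq), K2CO3 (1.2 eq), acetone, reflux
Reagents that add atoms: benzyl bromide, BrCc1ccccc1
Why: Regioselective Williamson etherification, since the 2-OH is hydrogen-bonded to the ester carbonyl and only the 4-OH reacts with one equivalent of halide in acetone.

Step 11
Reactants: 13 methyl 4-(benzyloxy)-2-hydroxy-6-methylbenzoate
Product: 14 methyl 4-(benzyloxy)-2-methoxy-6-methylbenzoate
Conditions: MeI (3 eq), K2CO3 (3 eq), DMF, 50 °C
Reagents that add atoms: iodomethane, CI
Why: Williamson O-methylation of the remaining chelated phenol under forcing conditions installs the 2'-OMe of the target.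

Step 12
Reactants: 14 methyl 4-(benzyloxy)-2-methoxy-6-methylbenzoate
Product: 15 4-(benzyloxy)-2-methoxy-6-methylbenzoic acid
Conditions: KOH (10 eq), DMSO–H2O 4:1, 90 °C; then 2 M HCl
Reagents that add atoms: potassium hydroxide, [K+].[OH-]
Why: Saponification of the hindered methyl ester as in step 9, with methyl and benzyl ethers unaffected.

Step 13
Reactants: 15 4-(benzyloxy)-2-methoxy-6-methylbenzoic acid
Product: 16 4-hydroxy-2-methoxy-6-methylbenzoic acid
Conditions: H2 (1 atm), 10% Pd/C, EtOAc–MeOH, rt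
Reagents that add atoms: none
Why: Hydrogenolysis of the benzyl aryl ether frees the 4-OH under neutral conditions at room temperature.

Step 14
Reactants: 16 4-hydroxy-2-methoxy-6-methylbenzoic acid
Product: 17 prop-2-en-1-yl 4-hydroxy-2-methoxy-6-methylbenzoate (ring B, allyl ester)
Conditions: allyl bromide (1.05 eq), KHCO3 (1.2 eq), DMF, rt
Reagents that add atoms: allyl bromide, C=CCBr
Why: Chemoselective SN2 O-alkylation of the carboxylate, because bicarbonate deprotonates the acid (pKa about 4) but not the phenol (pKa about 9).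

Step 15
Reactants: 7 methyl 2,4-bis(benzyloxy)-6-methylbenzoate
Product: 18 2,4-bis(benzyloxy)-6-methylbenzoic acid
Conditions: KOH (10 eq), DMSO–H2O 4:1, 90 °C; then 2 M HCl
Reagents that add atoms: potassium hydroxide, [K+].[OH-]
Why: Saponification of the protected ester gives a stable acid and avoids heating unprotected orsellinate in alkali, which risks decarboxylation.

Step 16
Reactants: 18 2,4-bis(benzyloxy)-6-methylbenzoic acid
Product: 19 2,4-dihydroxy-6-methylbenzoic acid (orsellinic acid)
Conditions: H2 (1 atm), 10% Pd/C, EtOAc, rt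
Reagents that add atoms: none
Why: Hydrogenolysis of both benzyl ethers releases orsellinic acid under neutral conditions at room temperature, where it does not decarboxylate.

Step 17
Reactants: 19 2,4-dihydroxy-6-methylbenzoic acid
Product: 20 benzyl 2,4-dihydroxy-6-methylbenzoate (benzyl orsellinate, ring C)
Conditions: BnBr (1.05 eq), KHCO3 (1.2 eq), DMF, rt
Reagents that add atoms: benzyl bromide, BrCc1ccccc1
Why: Chemoselective SN2 alkylation of the carboxylate with bicarbonate as base leaves both phenols free.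

Step 18
Reactants: 12 3,4,6-tris(benzyloxy)-2-methylbenzoic acid; 17 prop-2-en-1-yl 4-hydroxy-2-methoxy-6-methylbenzoate
Product: 22 prop-2-en-1-yl 2-methoxy-6-methyl-4-{[3,4,6-tris(benzyloxy)-2-methylbenzoyl]oxy}benzoate, via mixed trifluoroacetic anhydride 21 (not isolated)
Conditions: TFAA (3 eq), toluene, rt, 3 h; aq NaHCO3 work-up
Reagents that add atoms: none
Why: Esterification through the acyl trifluoroacetate (mixed-anhydride method), which for this hindered electron-rich acid reacts with acylium character and acylates the only free OH of 17, while benzyl ethers and the allyl ester tolerate TFA at room temperature.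

Step 19
Reactants: 22 prop-2-en-1-yl 2-methoxy-6-methyl-4-{[3,4,6-tris(benzyloxy)-2-methylbenzoyl]oxy}benzoate
Product: 23 2-methoxy-6-methyl-4-{[3,4,6-tris(benzyloxy)-2-methylbenzoyl]oxy}benzoic acid
Conditions: Pd(PPh3)4 (5 mol %), N-methylaniline (3 eq), THF, rt
Reagents that add atoms: none
Why: Tsuji–Trost deallylation, in which Pd(0) ionises the allyl ester to a π-allyl complex trapped by N-methylaniline, a scavenger too weakly nucleophilic to attack the depside ester; benzyl ethers are untouched.

Step 20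
Reactants: 23 2-methoxy-6-methyl-4-{[3,4,6-tris(benzyloxy)-2-methylbenzoyl]oxy}benzoic acid; 20 benzyl 2,4-dihydroxy-6-methylbenzoate
Product: 25 benzyl 2-hydroxy-4-[(2-methoxy-6-methyl-4-{[3,4,6-tris(benzyloxy)-2-methylbenzoyl]oxy}benzoyl)oxy]-6-methylbenzoate, via mixed trifluoroacetic anhydride 24 (not isolated)
Conditions: TFAA (3 eq), toluene, rt, 4 h; aq NaHCO3 work-up
Reagents that add atoms: none
Why: Mixed-anhydride (TFAA) esterification that is selective for the 4-OH of 20, because the 2-OH is hydrogen-bonded to the benzyl ester carbonyl and sterically shielded; any aryl trifluoroacetate is cleaved on bicarbonate work-up.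

Step 21
Reactants: 25 benzyl 2-hydroxy-4-[(2-methoxy-6-methyl-4-{[3,4,6-tris(benzyloxy)-2-methylbenzoyl]oxy}benzoyl)oxy]-6-methylbenzoate
Product: 26 target
Conditions: H2 (1 atm), 10% Pd/C, EtOAc–THF, rt; filter and concentrate under N2
Reagents that add atoms: none
Why: Global hydrogenolysis removes the three benzyl ethers and the benzyl ester in one operation, while the two aryl ester links and the methyl ether are inert to Pd/H2.

**Compound list**
1 | methyl acetoacetate | CC(=O)CC(=O)OC | starting material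
2 | methyl (E)-but-2-enoate | C/C=C/C(=O)OC | starting material
3 | dimethyl 2-acetyl-3-methylpentanedioate (Michael adduct, diastereomer mixture, not isolated) | COC(=O)CC(C)C(C(C)=O)C(=O)OC | intermediate
4 | methyl 6-methyl-2,4-dioxocyclohexane-1-carboxylate (racemic, largely enolised) | COC(=O)C1C(C)CC(=O)CC1=O | intermediate
5 | methyl 3,5-dibromo-2,4-dihydroxy-6-methylbenzoate | COC(=O)c1c(C)c(Br)c(O)c(Br)c1O | intermediate
6 | methyl 2,4-dihydroxy-6-methylbenzoate | COC(=O)c1c(C)cc(O)cc1O | intermediate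
7 | methyl 2,4-bis(benzyloxy)-6-methylbenzoate | COC(=O)c1c(C)cc(OCc2ccccc2)cc1OCc1ccccc1 | intermediate
8 | methyl 4,6-bis(benzyloxy)-3-bromo-2-methylbenzoate | COC(=O)c1c(C)c(Br)c(OCc2ccccc2)cc1OCc1ccccc1 | intermediate
9 | methyl 4,6-bis(benzyloxy)-2-methyl-3-(4,4,5,5-tetramethyl-1,3,2-dioxaborolan-2-yl)benzoate | COC(=O)c1c(C)c(B2OC(C)(C)C(C)(C)O2)c(OCc2ccccc2)cc1OCc1ccccc1 | intermediate
10 | methyl 4,6-bis(benzyloxy)-3-hydroxy-2-methylbenzoate | COC(=O)c1c(C)c(O)c(OCc2ccccc2)cc1OCc1ccccc1 | intermediate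
11 | methyl 3,4,6-tris(benzyloxy)-2-methylbenzoate | COC(=O)c1c(C)c(OCc2ccccc2)c(OCc2ccccc2)cc1OCc1ccccc1 | intermediate
12 | 3,4,6-tris(benzyloxy)-2-methylbenzoic acid | OC(=O)c1c(C)c(OCc2ccccc2)c(OCc2ccccc2)cc1OCc1ccccc1 | intermediate
13 | methyl 4-(benzyloxy)-2-hydroxy-6-methylbenzoate | COC(=O)c1c(C)cc(OCc2ccccc2)cc1O | intermediate
14 | methyl 4-(benzyloxy)-2-methoxy-6-methylbenzoate | COC(=O)c1c(C)cc(OCc2ccccc2)cc1OC | intermediate
15 | 4-(benzyloxy)-2-methoxy-6-methylbenzoic acid | COc1cc(OCc2ccccc2)cc(C)c1C(=O)O | intermediate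
16 | 4-hydroxy-2-methoxy-6-methylbenzoic acid | COc1cc(O)cc(C)c1C(=O)O | intermediate
17 | prop-2-en-1-yl 4-hydroxy-2-methoxy-6-methylbenzoate | C=CCOC(=O)c1c(C)cc(O)cc1OC | intermediate
18 | 2,4-bis(benzyloxy)-6-methylbenzoic acid | Cc1cc(OCc2ccccc2)cc(OCc2ccccc2)c1C(=O)O | intermediate
19 | 2,4-dihydroxy-6-methylbenzoic acid | Cc1cc(O)cc(O)c1C(=O)O | intermediate
20 | benzyl 2,4-dihydroxy-6-methylbenzoate | Cc1cc(O)cc(O)c1C(=O)OCc1ccccc1 | intermediate
21 | 3,4,6-tris(benzyloxy)-2-methylbenzoic trifluoroacetic anhydride (not isolated) | O=C(OC(=O)C(F)(F)F)c1c(C)c(OCc2ccccc2)c(OCc2ccccc2)cc1OCc1ccccc1 | intermediate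
22 | prop-2-en-1-yl 2-methoxy-6-methyl-4-{[3,4,6-tris(benzyloxy)-2-methylbenzoyl]oxy}benzoate | C=CCOC(=O)c1c(C)cc(OC(=O)c2c(C)c(OCc3ccccc3)c(OCc3ccccc3)cc2OCc2ccccc2)cc1OC | intermediate
23 | 2-methoxy-6-methyl-4-{[3,4,6-tris(benzyloxy)-2-methylbenzoyl]oxy}benzoic acid | COc1cc(OC(=O)c2c(C)c(OCc3ccccc3)c(OCc3ccccc3)cc2OCc2ccccc2)cc(C)c1C(=O)O | intermediate
24 | 2-methoxy-6-methyl-4-{[3,4,6-tris(benzyloxy)-2-methylbenzoyl]oxy}benzoic trifluoroacetic anhydride (not isolated) | COc1cc(OC(=O)c2c(C)c(OCc3ccccc3)c(OCc3ccccc3)cc2OCc2ccccc2)cc(C)c1C(=O)OC(=O)C(F)(F)F | intermediate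
25 | benzyl 2-hydroxy-4-[(2-methoxy-6-methyl-4-{[3,4,6-tris(benzyloxy)-2-methylbenzoyl]oxy}benzoyl)oxy]-6-methylbenzoate | COc1cc(OC(=O)c2c(C)c(OCc3ccccc3)c(OCc3ccccc3)cc2OCc2ccccc2)cc(C)c1C(=O)Oc1cc(C)c(C(=O)OCc2ccccc2)c(O)c1 | intermediate
26 | 2-hydroxy-4-({2-methoxy-6-methyl-4-[(3,4,6-trihydroxy-2-methylbenzoyl)oxy]benzoyl}oxy)-6-methylbenzoic acid | COc1cc(OC(=O)c2c(O)cc(O)c(O)c2C)cc(C)c1C(=O)Oc1cc(C)c(C(=O)O)c(O)c1 | target

**Totals**
Total step count: 21.
Longest linear sequence: 13 steps (1, 2, 3, 4, 5, 6, 7, 8, 9, 18, 19, 20, 21).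

**Three steps most likely to fail**

Step 6 (borylation of the di-ortho-substituted, electron-rich bromide 8; protodebromination may dominate, and it depends on the C5 selectivity of step 5). The fallback abandons the halide and hydroxylates para to a phenoxide by Elbs persulfate oxidation, where the regiochemistry is fixed by mechanism. It sets out from 6: K2S2O8 in cold aqueous KOH gives potassium 4,6-dihydroxy-3-(methoxycarbonyl)-2-methylphenyl sulfate F1, and warm dilute HCl hydrolyses this to methyl 3,4,6-trihydroxy-2-methylbenzoate F2. Tribenzylation of F2 (BnBr, K2CO3, DMF, 60 °C, under N2) comes back to the route at 11. The expected price is a modest Elbs yield on cheap material.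

Step 20 (acylation must pick the 4-OH of 20 over the chelated 2-OH, with a hindered acid). The fallback removes the choice by using a C-ring partner with one free OH. It sets out from 20: allyl bromide and K2CO3 in acetone give benzyl 2-hydroxy-6-methyl-4-(prop-2-en-1-yloxy)benzoate F3. BnBr and K2CO3 in DMF at 60 °C give benzyl 2-(benzyloxy)-6-methyl-4-(prop-2-en-1-yloxy)benzoate F4. Pd(PPh3)4 and morpholine in THF then give benzyl 2-(benzyloxy)-4-hydroxy-6-methylbenzoate F5. Coupling of F5 with acid 23 through 24 (TFAA, toluene) gives benzyl 2-(benzyloxy)-4-[(2-methoxy-6-methyl-4-{[3,4,6-tris(benzyloxy)-2-methylbenzoyl]oxy}benzoyl)oxy]-6-methylbenzoate F6. Hydrogenolysis as in step 21 comes back to the route at 26.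

Step 9 (saponification of the most hindered ester 11 may stall or need temperatures that erode the benzyl ethers). The fallback reaches the acid by a redox detour instead of acyl substitution. It sets out from 11: LiAlH4 in THF (0 °C → rt) gives [3,4,6-tris(benzyloxy)-2-methylphenyl]methanol F7, and MnO2 in CH2Cl2 gives 3,4,6-tris(benzyloxy)-2-methylbenzaldehyde F8. Pinnick oxidation (NaClO2, NaH2PO4, 2-methyl-2-butene, t-BuOH–H2O) comes back to the route at 12.

**Further compounds**
F1 | step 6 | potassium 4,6-dihydroxy-3-(methoxycarbonyl)-2-methylphenyl sulfate | COC(=O)c1c(C)c(OS(=O)(=O)[O-])c(O)cc1O.[K+]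
F2 | step 6 | methyl 3,4,6-trihydroxy-2-methylbenzoate | COC(=O)c1c(C)c(O)c(O)cc1O
F3 | step 20 | benzyl 2-hydroxy-6-methyl-4-(prop-2-en-1-yloxy)benzoate | C=CCOc1cc(C)c(C(=O)OCc2ccccc2)c(O)c1
F4 | step 20 | benzyl 2-(benzyloxy)-6-methyl-4-(prop-2-en-1-yloxy)benzoate | C=CCOc1cc(C)c(C(=O)OCc2ccccc2)c(OCc2ccccc2)c1
F5 | step 20 | benzyl 2-(benzyloxy)-4-hydroxy-6-methylbenzoate | Cc1cc(O)cc(OCc2ccccc2)c1C(=O)OCc1ccccc1
F6 | step 20 | benzyl 2-(benzyloxy)-4-[(2-methoxy-6-methyl-4-{[3,4,6-tris(benzyloxy)-2-methylbenzoyl]oxy}benzoyl)oxy]-6-methylbenzoate | COc1cc(OC(=O)c2c(C)c(OCc3ccccc3)c(OCc3ccccc3)cc2OCc2ccccc2)cc(C)c1C(=O)Oc1cc(C)c(C(=O)OCc2ccccc2)c(OCc2ccccc2)c1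
F7 | step 9 | [3,4,6-tris(benzyloxy)-2-methylphenyl]methanol | OCc1c(C)c(OCc2ccccc2)c(OCc2ccccc2)cc1OCc1ccccc1
F8 | step 9 | 3,4,6-tris(benzyloxy)-2-methylbenzaldehyde | O=Cc1c(C)c(OCc2ccccc2)c(OCc2ccccc2)cc1OCc1ccccc1
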